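**Retrosynthetic overview**
- The target is an achiral, symmetric methylene-bis(gigantol). The last operation is a global O-desilylation of its tetra-TIPS ether.
- Both aryl–CH2CH2 bonds are cut at once. A double B-alkyl Suzuki coupling joins a central 2,2'-dichlorodiarylmethane to the 9-BBN adduct of TIPS-protected 4-vinylguaiacol.
- The central Ar–CH2–Ar comes from the diaryl carbinol by ionic deoxygenation. The carbinol comes from two aryllithiums and ethyl formate as a C1 linchpin.
- Regiocontrol comes from directed ortho-lithiation of TIPS-protected 3-chloro-5-methoxyphenol between Cl and OMe, para to OTIPS. Chlorine first directs the lithiation and later serves as the coupling handle.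
- No ring is formed. All four benzene rings are bought.

**Assumption:** the SMILES has no stereocentre and no double-bond geometry. The target is therefore achiral, there is no enantiomer to select, and no step sets stereochemistry.

**Step 1**
Reactants: 1 3-chloro-5-methoxyphenol
Product: 2 (3-chloro-5-methoxyphenoxy)triisopropylsilane
Conditions: TIPSCl (1.1 equiv), imidazole (2 equiv), DMF, 0 °C → rt
Reagents that add atoms: triisopropylsilyl chloride, CC(C)[Si](Cl)(C(C)C)C(C)C
Why: Imidazole-promoted O-silylation of the only OH removes the acidic proton and installs a bulky, non-coordinating group that shields both of its ortho positions in the next step; no stereocentre is formed.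

**Step 2**
Reactants: 2 (3-chloro-5-methoxyphenoxy)triisopropylsilane (2 equiv per formate)
Product: 5 bis[2-chloro-6-methoxy-4-(triisopropylsilyloxy)phenyl]methanol, via [2-chloro-6-methoxy-4-(triisopropylsilyloxy)phenyl]lithium 3 (not isolated), via 2-chloro-6-methoxy-4-(triisopropylsilyloxy)benzaldehyde 4 (not isolated)
Conditions: s-BuLi (1.05 equiv), THF, −78 °C, 1.5 h; HCO2Et (0.48 equiv), −78 °C, 2 h; H2O
Reagents that add atoms: ethyl formate, CCOC=O
Why: Directed ortho-metalation removes the C–H flanked by OMe (coordination) and Cl (inductive acidification) while the sites next to OTIPS are blocked, and the aryllithium adds twice to the formate (addition–elimination, then 1,2-addition), so the bridge carbon sits ortho to OMe, ortho to Cl and para to OTIPS in both rings; the carbinol carbon bears two identical aryl groups and is not a stereocentre.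

**Step 3**
Reactants: 5 bis[2-chloro-6-methoxy-4-(triisopropylsilyloxy)phenyl]methanol
Product: 6 bis[2-chloro-6-methoxy-4-(triisopropylsilyloxy)phenyl]methane
Conditions: Et3SiH (3 equiv), TFA (10 equiv), CH2Cl2, 0 °C, 30 min
Reagents that add atoms: none
Why: In this ionic hydrogenation (Kursanov–Parnes) the carbinol ionises easily to a diarylmethyl cation stabilised by the o-OMe and p-OSi groups, and the silane traps it with hydride faster than the aryl TIPS ethers, OMe or Ar–Cl groups react.

**Step 4**
Reactants: 7 2-methoxy-4-vinylphenol (4-vinylguaiacol)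
Product: 8 triisopropyl(2-methoxy-4-vinylphenoxy)silane
Conditions: TIPSCl (1.1 equiv), imidazole (2 equiv), DMF, 0 °C → rt
Reagents that add atoms: triisopropylsilyl chloride, CC(C)[Si](Cl)(C(C)C)C(C)C
Why: Standard O-silylation masks the phenol against 9-BBN and base and uses the same protecting group as ring A, so one final deprotection is enough.

**Step 5**
Reactants: 6 bis[2-chloro-6-methoxy-4-(triisopropylsilyloxy)phenyl]methane; 8 triisopropyl(2-methoxy-4-vinylphenoxy)silane (2.6 equiv)
Product: 10 bis{2-methoxy-6-[2-(3-methoxy-4-triisopropylsilyloxyphenyl)ethyl]-4-(triisopropylsilyloxy)phenyl}methane, via 9-{2-[3-methoxy-4-(triisopropylsilyloxy)phenyl]ethyl}-9-borabicyclo[3.3.1]nonane 9 (not isolated)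
Conditions: 8, 9-BBN-H (2.7 equiv), THF, 0 °C → rt; then 6, Pd(OAc)2 (5 mol %), SPhos (10 mol %), K3PO4·H2O (6 equiv), THF, 65 °C
Reagents that add atoms: none
Why: Anti-Markovnikov Brown hydroboration of the styrene followed by a twofold B-alkyl Suzuki–Miyaura coupling builds both saturated CH2CH2 links directly, because each C–Cl is meta to both oxygens (not deactivated) and has only one ortho substituent, which Pd/SPhos tolerates.

**Step 6**
Reactants: 10 bis{2-methoxy-6-[2-(3-methoxy-4-triisopropylsilyloxyphenyl)ethyl]-4-(triisopropylsilyloxy)phenyl}methane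
Product: 11 4,4'-methylenebis{5-[2-(4-hydroxy-3-methoxyphenyl)ethyl]-3-methoxyphenol} (target)
Conditions: TBAF (4.4 equiv), AcOH (4.4 equiv), THF, 0 °C → rt, N2
Reagents that add atoms: none
Why: Fluoride-mediated desilylation, driven by the Si–F bond, cleaves all four aryl TIPS ethers, and the acetic acid buffer protonates the electron-rich phenoxides so they are not oxidised; the methyl ethers and the diarylmethane are untouched.

**Compound list**
1 | 3-chloro-5-methoxyphenol | COc1cc(O)cc(Cl)c1 | starting material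
2 | (3-chloro-5-methoxyphenoxy)triisopropylsilane | COc1cc(Cl)cc(O[Si](C(C)C)(C(C)C)C(C)C)c1 | intermediate
3 | [2-chloro-6-methoxy-4-(triisopropylsilyloxy)phenyl]lithium | [Li]c1c(Cl)cc(O[Si](C(C)C)(C(C)C)C(C)C)cc1OC | intermediate
4 | 2-chloro-6-methoxy-4-(triisopropylsilyloxy)benzaldehyde | O=Cc1c(Cl)cc(O[Si](C(C)C)(C(C)C)C(C)C)cc1OC | intermediate
5 | bis[2-chloro-6-methoxy-4-(triisopropylsilyloxy)phenyl]methanol | OC(c1c(Cl)cc(O[Si](C(C)C)(C(C)C)C(C)C)cc1OC)c1c(Cl)cc(O[Si](C(C)C)(C(C)C)C(C)C)cc1OC | intermediate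
6 | bis[2-chloro-6-methoxy-4-(triisopropylsilyloxy)phenyl]methane | COc1cc(O[Si](C(C)C)(C(C)C)C(C)C)cc(Cl)c1Cc1c(Cl)cc(O[Si](C(C)C)(C(C)C)C(C)C)cc1OC | intermediate
7 | 2-methoxy-4-vinylphenol | C=Cc1ccc(O)c(OC)c1 | starting material
8 | triisopropyl(2-methoxy-4-vinylphenoxy)silane | C=Cc1ccc(O[Si](C(C)C)(C(C)C)C(C)C)c(OC)c1 | intermediate
9 | 9-{2-[3-methoxy-4-(triisopropylsilyloxy)phenyl]ethyl}-9-borabicyclo[3.3.1]nonane | COc1cc(CCB2C3CCCC2CCC3)ccc1O[Si](C(C)C)(C(C)C)C(C)C | intermediate
10 | bis{2-methoxy-6-[2-(3-methoxy-4-triisopropylsilyloxyphenyl)ethyl]-4-(triisopropylsilyloxy)phenyl}methane | COc1cc(CCc2cc(O[Si](C(C)C)(C(C)C)C(C)C)cc(OC)c2Cc2c(CCc3ccc(O[Si](C(C)C)(C(C)C)C(C)C)c(OC)c3)cc(O[Si](C(C)C)(C(C)C)C(C)C)cc2OC)ccc1O[Si](C(C)C)(C(C)C)C(C)C | intermediate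
11 | 4,4'-methylenebis{5-[2-(4-hydroxy-3-methoxyphenyl)ethyl]-3-methoxyphenol} (achiral) | COc1cc(CCc2cc(O)cc(OC)c2Cc2c(CCc3ccc(O)c(OC)c3)cc(O)cc2OC)ccc1O | target

**Total step count:** 6.
**Longest linear sequence:** 5 (Steps 1, 2, 3, 5, 6).

**Three steps most likely to fail**

Step 2 is the most exposed. Aryllithium 3 can lose LiCl to give an aryne if the flask warms, and the second addition has to build a tetra-ortho-substituted carbinol in the same pot. The fallback replaces the carbonyl-addition linchpin with an sp2–sp3 cross-coupling. It sets out from 2 and comes back at 6, so 5 and Step 3 are by-passed.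
- 2 is lithiated as before to 3. One half is quenched with DMF, and aldehyde 4 is now isolated.
- 4 is reduced (NaBH4, MeOH, 0 °C) to [2-chloro-6-methoxy-4-(triisopropylsilyloxy)phenyl]methanol F1.
- F1 is brominated (PBr3, CH2Cl2, 0 °C) to [4-(bromomethyl)-3-chloro-5-methoxyphenoxy]triisopropylsilane F2.
- The other half of 3 is transmetalated (ZnCl2, THF, −78 °C → rt) to [2-chloro-6-methoxy-4-(triisopropylsilyloxy)phenyl]zinc chloride F3, which no longer eliminates to an aryne.
- Negishi coupling of F2 with F3 (Pd(PPh3)4 5 mol %, THF, rt to 50 °C, Ar–Cl inert) gives 6.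

Step 5 is next. Two couplings must occur beside a bulky diarylmethyl group, and slow transmetalation, β-hydride elimination or protodeboronation of the alkylborane could leave mono-coupled or reduced material. The fallback drops the organoboron sp3 partner and uses vinylation followed by saturation. It sets out from 6 (with 8) and comes back at 10.
- A double Mizoroki–Heck reaction of 6 with styrene 8 (Pd2(dba)3, [HP(t-Bu)3]BF4, Cy2NMe, dioxane, 100 °C) gives bis{2-methoxy-6-[(E)-2-(3-methoxy-4-triisopropylsilyloxyphenyl)ethenyl]-4-(triisopropylsilyloxy)phenyl}methane F4.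
- Hydrogenation of F4 (H2 1 atm, 10 % Pd/C, EtOAc, rt) saturates both alkenes to give 10.

Step 3 is third. The strongly acidic medium could desilylate the para-OTIPS cation through a quinone methide, or fragment the very electron-rich carbinol by ipso-protonation. The fallback is a neutral radical deoxygenation (Barton–McCombie). It sets out from 5 and comes back at 6.
- 5 is converted (NaH, CS2, then MeI, THF, 0 °C → rt) to O-{bis[2-chloro-6-methoxy-4-(triisopropylsilyloxy)phenyl]methyl} S-methyl dithiocarbonate F5.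
- F5 is reduced with Bu3SnH/AIBN (toluene, 90 °C) to 6. The aryl chlorides and silyl ethers are inert under these conditions.

**Further compounds**
F1 | step 2 | [2-chloro-6-methoxy-4-(triisopropylsilyloxy)phenyl]methanol | OCc1c(Cl)cc(O[Si](C(C)C)(C(C)C)C(C)C)cc1OC
F2 | step 2 | [4-(bromomethyl)-3-chloro-5-methoxyphenoxy]triisopropylsilane | BrCc1c(Cl)cc(O[Si](C(C)C)(C(C)C)C(C)C)cc1OC
F3 | step 2 | [2-chloro-6-methoxy-4-(triisopropylsilyloxy)phenyl]zinc chloride | Cl[Zn]c1c(Cl)cc(O[Si](C(C)C)(C(C)C)C(C)C)cc1OC
F4 | step 5 | bis{2-methoxy-6-[(E)-2-(3-methoxy-4-triisopropylsilyloxyphenyl)ethenyl]-4-(triisopropylsilyloxy)phenyl}methane | COc1cc(/C=C/c2cc(O[Si](C(C)C)(C(C)C)C(C)C)cc(OC)c2Cc2c(/C=C/c3ccc(O[Si](C(C)C)(C(C)C)C(C)C)c(OC)c3)cc(O[Si](C(C)C)(C(C)C)C(C)C)cc2OC)ccc1O[Si](C(C)C)(C(C)C)C(C)C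
F5 | step 3 | O-{bis[2-chloro-6-methoxy-4-(triisopropylsilyloxy)phenyl]methyl} S-methyl dithiocarbonate | CSC(=S)OC(c1c(Cl)cc(O[Si](C(C)C)(C(C)C)C(C)C)cc1OC)c1c(Cl)cc(O[Si](C(C)C)(C(C)C)C(C)C)cc1OC
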